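Ring B is disconnected at the ring-fusion bond C5–C10 and at C6–C7 (drimane numbering). These bonds flank the C5–C6 edge, so ring B is the adduct of a C7=C8–C9=C10 diene and a C5=C6 dienophile, and the C1–C4 chain of ring A is their tether. The key step is therefore an iminium-catalysed enantioselective intramolecular Diels–Alder reaction of an acyclic (2E,8Z)-trienal that closes rings A and B at once and sets C5 and quaternary C10 (trans). The activating formyl group is then excised, C8 is set by hydrogenation, and an aryllithium is added to the C11 aldehyde; dehydration, formylation, sulfation and desilylation finish the target.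

Key step: step 5

Remark: drimane numbering is used (C4 gem-dimethyl carbon, C5 ring-fusion CH, C8 CH(CH3), C9 alkylidene carbon, C10 angular-methyl carbon, C11 benzylic carbon; arene C1′ bonded to C11, C6′ bearing the sulfate); the aryl hydrogen sulfates 29 and 30 are handled as salts and written in the neutral acid form, and 22–25 are epimeric at the acetal carbon and/or C11, centres that vanish in step 14.

Step 1
Reactants: 1 but-2-yn-1-ol; 2 isopropenylmagnesium bromide
Product: 4 (Z)-3-iodo-2-(prop-1-en-2-yl)but-2-en-1-ol, via cyclic alkenylmagnesium alkoxide 3 (not isolated)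
Conditions: 2 (3.5 equiv), THF/cyclohexane, 70 °C; then I2, THF, −40 to 0 °C; aq. NH4Cl/Na2S2O3
Reagents that add atoms: iodine, II
Why: Hydroxyl-directed anti-carbomagnesiation of the propargylic alkoxide places the isopropenyl group on the proximal alkyne carbon and magnesium on the distal one inside the five-membered chelate 3, and iodinolysis with retention should give the tetrasubstituted iodide with iodine cis to CH2OH and methyl cis to the isopropenyl group.

Step 2
Reactants: 5 2,2-dimethylpent-4-enal; 6 diethyl [2-(methoxy(methyl)amino)-2-oxoethyl]phosphonate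
Product: 7 (E)-N-methoxy-N,4,4-trimethylhepta-2,6-dienamide
Conditions: LiCl, DBU, MeCN, 0 °C to rt
Reagents that add atoms: none
Why: Horner–Wadsworth–Emmons olefination of a non-enolisable aldehyde with a stabilised phosphonate anion should give the E alkene.

Step 3
Reactants: 7 (E)-N-methoxy-N,4,4-trimethylhepta-2,6-dienamide; 4 (Z)-3-iodo-2-(prop-1-en-2-yl)but-2-en-1-ol
Product: 9 (2E,8Z)-9-(hydroxymethyl)-N-methoxy-N,4,4,8,10-pentamethylundeca-2,8,10-trienamide, via B-alkyl-9-borabicyclononane 8 (not isolated)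
Conditions: 9-BBN, THF, 0 °C to rt; then 4, Pd(dppf)Cl2 (5 mol %), AsPh3, aq. K3PO4, DMF, 50 °C
Reagents that add atoms: none
Why: 9-BBN hydroborates only the unhindered monosubstituted alkene of 7 (anti-Markovnikov), and the B-alkyl Suzuki–Miyaura coupling of 8 with the alkenyl iodide proceeds with retention, which fixes the 8Z geometry (chain cis to CH2OH, methyl cis to the isopropenyl group).

Step 4
Reactants: 9 (2E,8Z)-9-(hydroxymethyl)-N-methoxy-N,4,4,8,10-pentamethylundeca-2,8,10-trienamide
Product: 10 (2E,8Z)-9-(hydroxymethyl)-4,4,8,10-tetramethylundeca-2,8,10-trienal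
Conditions: i-Bu2AlH (2.3 equiv), THF, −78 °C; aq. potassium sodium tartrate
Reagents that add atoms: none
Why: Reduction of the N-methoxy-N-methylamide by i-Bu2AlH stops at the chelated hemiaminal aluminate, which releases the E enal only on work-up; the first equivalent of hydride is consumed by the free hydroxyl.

Step 5
Reactants: 10 (2E,8Z)-9-(hydroxymethyl)-4,4,8,10-tetramethylundeca-2,8,10-trienal
Product: 13 (1S,4aS,8aS)-4-(hydroxymethyl)-3,4a,8,8-tetramethyl-1,2,4a,5,6,7,8,8a-octahydronaphthalene-1-carbaldehyde, via trienyl iminium ion 11 (not isolated), via cycloadduct iminium ion 12 (not isolated)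
Conditions: (2S,5S)-5-benzyl-2-tert-butyl-3-methylimidazolidin-4-one·CF3CO2H (20 mol %), MeCN/H2O (98:2), 5 °C to rt
Reagents that add atoms: none
Why: Condensation of the enal with the amine salt gives the (E)-iminium ion 11, whose LUMO-lowered C5=C6 alkene is captured by the tethered s-cis diene C7=C8–C9=C10 in a concerted, asynchronous [4π+2π] cycloaddition that forms C6–C7 and C5–C10 together, and hydrolysis of 12 returns the catalyst. The closest known reaction type is the imidazolidinone-catalysed intramolecular Diels–Alder reaction of 2,7,9-decatrienals to trans-fused octalins. Ring B is closed by both new bonds as the six-membered cycloaddition ring, and ring A is closed in the same event by the C5–C10 bond through the four-carbon tether held chair-like (type 1 intramolecular mode). The benzyl group of the (5S)-configured catalyst covers one face of the iminium ion, so the diene should add to the open face and set C5 as S; the endo transition state then places the C10 methyl anti to H-5 (10S, trans fusion) and the formyl group at C6 cis to H-5, a centre erased in step 6. The step needs endo over exo selectivity, one enantioface and reaction of the enal alone; these are secured by the E enal, the 8Z diene geometry that puts the tether outside and the methyl inside at the diene terminus, the gem-dimethyl group that preorganises the tether, and iminium activation of a single alkene.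

Step 6
Reactants: 13 (1S,4aS,8aS)-4-(hydroxymethyl)-3,4a,8,8-tetramethyl-1,2,4a,5,6,7,8,8a-octahydronaphthalene-1-carbaldehyde
Product: 14 [(4aS,8aS)-2,5,5,8a-tetramethyl-3,4,4a,5,6,7,8,8a-octahydronaphthalen-1-yl]methanol
Conditions: RhCl(PPh3)3 (1.1 equiv), toluene, 110 °C
Reagents that add atoms: none
Why: Tsuji–Wilkinson decarbonylation (acyl C–H oxidative addition, CO extrusion, C–H reductive elimination) replaces the formyl group by hydrogen so that C6 becomes a methylene, while the tetrasubstituted alkene is too hindered to bind rhodium and the alcohol is inert.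

Step 7
Reactants: 14 [(4aS,8aS)-2,5,5,8a-tetramethyl-3,4,4a,5,6,7,8,8a-octahydronaphthalen-1-yl]methanol
Product: 15 [(1S,2S,4aS,8aS)-2,5,5,8a-tetramethyldecahydronaphthalen-1-yl]methanol
Conditions: H2 (60 bar), [Ir(cod)(PCy3)(py)]PF6 (10 mol %), CH2Cl2, rt
Reagents that add atoms: none
Why: Hydroxyl-directed homogeneous hydrogenation: the cationic iridium centre is held by the C11 hydroxyl and should add both hydrogens to the α face, opposite the axial C10 methyl, which sets C8 as S (β-methyl) and C9 as S.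

Step 8
Reactants: 15 [(1S,2S,4aS,8aS)-2,5,5,8a-tetramethyldecahydronaphthalen-1-yl]methanol
Product: 16 (1S,2S,4aS,8aS)-2,5,5,8a-tetramethyldecahydronaphthalene-1-carbaldehyde
Conditions: Pr4N[RuO4] (5 mol %), N-methylmorpholine N-oxide, 4 Å molecular sieves, CH2Cl2, rt
Reagents that add atoms: none
Why: Ley–Griffith oxidation converts the hindered primary alcohol to the aldehyde under neutral conditions without touching C8; the epimerisable C9 centre is erased in step 14.

Step 9
Reactants: 17 3,4-dihydroxybenzaldehyde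
Product: 18 3,4-bis(tert-butyldimethylsilyloxy)benzaldehyde
Conditions: TBSCl (2.3 equiv), imidazole, DMF, rt
Reagents that add atoms: tert-butyldimethylsilyl chloride, CC(C)(C)[Si](C)(C)Cl
Why: Silylation of both phenols gives catechol ethers that survive organolithium, weak acid and sulfation conditions and fall to fluoride at the end.

Step 10
Reactants: 18 3,4-bis(tert-butyldimethylsilyloxy)benzaldehyde
Product: 20 3,4-bis(tert-butyldimethylsilyloxy)phenol, via aryl formate 19 (not isolated)
Conditions: mCPBA, NaHCO3, CH2Cl2, 0 °C to rt; then MeOH, Et3N (cat.), 0 °C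
Reagents that add atoms: 3-chloroperoxybenzoic acid, OOC(=O)c1cccc(Cl)c1
Why: Baeyer–Villiger oxidation of the electron-rich benzaldehyde proceeds with aryl migration to formate 19 (Dakin-type outcome), and the very labile aryl formate is methanolysed under conditions that leave aryl silyl ethers intact.

Step 11
Reactants: 20 3,4-bis(tert-butyldimethylsilyloxy)phenol
Product: 21 2-bromo-4,5-bis(tert-butyldimethylsilyloxy)phenol
Conditions: NBS (1.0 equiv), CH2Cl2, −78 to −30 °C
Reagents that add atoms: N-bromosuccinimide, BrN1C(=O)CCC1=O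
Why: Electrophilic aromatic bromination should occur ortho to the free hydroxyl and para to a silyloxy group, the only doubly activated and unhindered position.

Step 12
Reactants: 21 2-bromo-4,5-bis(tert-butyldimethylsilyloxy)phenol
Product: 22 2-[2-bromo-4,5-bis(tert-butyldimethylsilyloxy)phenoxy]oxane (racemic)
Conditions: 3,4-dihydro-2H-pyran, PPTS (cat.), CH2Cl2, rt
Reagents that add atoms: 3,4-dihydro-2H-pyran, C1=COCCC1
Why: Acid-catalysed addition of the phenol to the enol ether gives a tetrahydropyranyl acetal that tolerates organolithium reagents and leaves under the mild acid of step 14.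

Step 13
Reactants: 22 2-[2-bromo-4,5-bis(tert-butyldimethylsilyloxy)phenoxy]oxane; 16 (1S,2S,4aS,8aS)-2,5,5,8a-tetramethyldecahydronaphthalene-1-carbaldehyde
Product: 24 [4,5-bis(tert-butyldimethylsilyloxy)-2-(oxan-2-yloxy)phenyl][(1S,2S,4aS,8aS)-2,5,5,8a-tetramethyldecahydronaphthalen-1-yl]methanol (carbinol/acetal epimers), via aryllithium 23 (not isolated)
Conditions: t-BuLi (2.0 equiv), THF, −78 °C; then 16, −78 to −40 °C; H2O
Reagents that add atoms: none
Why: Bromine–lithium exchange gives aryllithium 23, stabilised by the ortho acetal oxygen and with no silyloxy group ortho to lithium (no silyl migration), and its 1,2-addition to the hindered aldehyde forms the C11–aryl bond.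

Step 14
Reactants: 24 [4,5-bis(tert-butyldimethylsilyloxy)-2-(oxan-2-yloxy)phenyl][(1S,2S,4aS,8aS)-2,5,5,8a-tetramethyldecahydronaphthalen-1-yl]methanol
Product: 26 4,5-bis(tert-butyldimethylsilyloxy)-2-{(E)-[(2S,4aS,8aS)-2,5,5,8a-tetramethyloctahydronaphthalen-1(2H)-ylidene]methyl}phenol, via phenol carbinol 25 (not isolated)
Conditions: PPTS (0.3 equiv), EtOH (10 equiv), toluene, 70 °C
Reagents that add atoms: none
Why: Acetal exchange with ethanol frees the phenol (25) and the doubly oxygen-stabilised benzylic alcohol then dehydrates by an E1 pathway with loss of H-9, giving the E alkene because the aryl group turns away from quaternary C10 towards C8, whose equatorial hydrogen lies in the alkene plane.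

Step 15
Reactants: 26 4,5-bis(tert-butyldimethylsilyloxy)-2-{(E)-[(2S,4aS,8aS)-2,5,5,8a-tetramethyloctahydronaphthalen-1(2H)-ylidene]methyl}phenol
Product: 28 5,6-bis(tert-butyldimethylsilyloxy)-2-hydroxy-3-{(E)-[(2S,4aS,8aS)-2,5,5,8a-tetramethyloctahydronaphthalen-1(2H)-ylidene]methyl}benzaldehyde, via hydroxymethyl phenol 27 (not isolated)
Conditions: MgCl2, Et3N, (CH2O)n, THF, reflux
Reagents that add atoms: formaldehyde (as paraformaldehyde), C=O
Why: Magnesium phenoxide-directed ortho-formylation: formaldehyde is delivered within the magnesium chelate to C5′, the only free position ortho to the hydroxyl, and the benzylic alkoxide of 27 is oxidised by a second formaldehyde through Oppenauer-type hydride transfer.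

Step 16
Reactants: 28 5,6-bis(tert-butyldimethylsilyloxy)-2-hydroxy-3-{(E)-[(2S,4aS,8aS)-2,5,5,8a-tetramethyloctahydronaphthalen-1(2H)-ylidene]methyl}benzaldehyde
Product: 29 3,4-bis(tert-butyldimethylsilyloxy)-2-formyl-6-{(E)-[(2S,4aS,8aS)-2,5,5,8a-tetramethyloctahydronaphthalen-1(2H)-ylidene]methyl}phenyl hydrogen sulfate
Conditions: SO3·pyridine, pyridine, 50 °C; then aq. NaHCO3
Reagents that add atoms: sulfur trioxide–pyridine complex, [O-]S(=O)(=O)[n+]1ccccc1
Why: O-Sulfonation of the only free hydroxyl by the sulfur trioxide–pyridine complex gives the aryl sulfate monoester, the catechol oxygens being masked as silyl ethers.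

Step 17
Reactants: 29 3,4-bis(tert-butyldimethylsilyloxy)-2-formyl-6-{(E)-[(2S,4aS,8aS)-2,5,5,8a-tetramethyloctahydronaphthalen-1(2H)-ylidene]methyl}phenyl hydrogen sulfate
Product: 30 2-formyl-3,4-dihydroxy-6-{(E)-[(2S,4aS,8aS)-2,5,5,8a-tetramethyloctahydronaphthalen-1(2H)-ylidene]methyl}phenyl hydrogen sulfate (CNP0149861.1)
Conditions: HF·pyridine, pyridine/THF, 0 °C to rt; then sulfonic acid resin (H+ form), MeOH/H2O, 0 °C
Reagents that add atoms: none
Why: Fluoride cleaves both aryl silyl ethers through pentacoordinate silicon while the sulfate monoester, the aldehyde and the alkene are inert, and brief contact with acidic resin returns the hydrogen sulfate form.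

Compound list
1 | but-2-yn-1-ol | CC#CCO | starting material
2 | isopropenylmagnesium bromide | CC(=C)[Mg]Br | starting material
3 | 3-methyl-4-(prop-1-en-2-yl)-2,5-dihydro-1,2-oxamagnesole (cyclic alkenylmagnesium alkoxide) | CC1=C(C(C)=C)CO[Mg]1 | intermediate
4 | (Z)-3-iodo-2-(prop-1-en-2-yl)but-2-en-1-ol | C/C(I)=C(/CO)C(C)=C | intermediate
5 | 2,2-dimethylpent-4-enal | C=CCC(C)(C)C=O | starting material
6 | diethyl [2-(methoxy(methyl)amino)-2-oxoethyl]phosphonate | CCOP(=O)(OCC)CC(=O)N(C)OC | starting material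
7 | (E)-N-methoxy-N,4,4-trimethylhepta-2,6-dienamide | C=CCC(C)(C)/C=C/C(=O)N(C)OC | intermediate
8 | (E)-7-(9-borabicyclo[3.3.1]nonan-9-yl)-N-methoxy-N,4,4-trimethylhept-2-enamide | CON(C)C(=O)/C=C/C(C)(C)CCCB1C2CCCC1CCC2 | intermediate
9 | (2E,8Z)-9-(hydroxymethyl)-N-methoxy-N,4,4,8,10-pentamethylundeca-2,8,10-trienamide | C/C(CCCC(C)(C)/C=C/C(=O)N(C)OC)=C(/CO)C(C)=C | intermediate
10 | (2E,8Z)-9-(hydroxymethyl)-4,4,8,10-tetramethylundeca-2,8,10-trienal | C/C(CCCC(C)(C)/C=C/C=O)=C(/CO)C(C)=C | intermediate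
11 | iminium ion of 10 with (2S,5S)-5-benzyl-2-tert-butyl-3-methylimidazolidin-4-one | CC(C)(C)[C@H]1[N+](=C/C=C/C(C)(C)CCC/C(C)=C(\CO)C(C)=C)[C@@H](Cc2ccccc2)C(=O)N1C | intermediate
12 | iminium ion of cycloadduct 13 with the same imidazolidinone | CC(C)(C)[C@H]1[N+](=C[C@H]2CC(C)=C(CO)[C@@]3(C)CCCC(C)(C)[C@H]23)[C@@H](Cc2ccccc2)C(=O)N1C | intermediate
13 | (1S,4aS,8aS)-4-(hydroxymethyl)-3,4a,8,8-tetramethyl-1,2,4a,5,6,7,8,8a-octahydronaphthalene-1-carbaldehyde | CC1=C(CO)[C@@]2(C)CCCC(C)(C)[C@@H]2[C@@H](C=O)C1 | intermediate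
14 | [(4aS,8aS)-2,5,5,8a-tetramethyl-3,4,4a,5,6,7,8,8a-octahydronaphthalen-1-yl]methanol | CC1=C(CO)[C@@]2(C)CCCC(C)(C)[C@@H]2CC1 | intermediate
15 | [(1S,2S,4aS,8aS)-2,5,5,8a-tetramethyldecahydronaphthalen-1-yl]methanol | C[C@H]1CC[C@H]2C(C)(C)CCC[C@]2(C)[C@H]1CO | intermediate
16 | (1S,2S,4aS,8aS)-2,5,5,8a-tetramethyldecahydronaphthalene-1-carbaldehyde | C[C@H]1CC[C@H]2C(C)(C)CCC[C@]2(C)[C@H]1C=O | intermediate
17 | 3,4-dihydroxybenzaldehyde | O=Cc1ccc(O)c(O)c1 | starting material
18 | 3,4-bis(tert-butyldimethylsilyloxy)benzaldehyde | O=Cc1ccc(O[Si](C)(C)C(C)(C)C)c(O[Si](C)(C)C(C)(C)C)c1 | intermediate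
19 | 3,4-bis(tert-butyldimethylsilyloxy)phenyl formate | O=COc1ccc(O[Si](C)(C)C(C)(C)C)c(O[Si](C)(C)C(C)(C)C)c1 | intermediate
20 | 3,4-bis(tert-butyldimethylsilyloxy)phenol | Oc1ccc(O[Si](C)(C)C(C)(C)C)c(O[Si](C)(C)C(C)(C)C)c1 | intermediate
21 | 2-bromo-4,5-bis(tert-butyldimethylsilyloxy)phenol | Oc1cc(O[Si](C)(C)C(C)(C)C)c(O[Si](C)(C)C(C)(C)C)cc1Br | intermediate
22 | 2-[2-bromo-4,5-bis(tert-butyldimethylsilyloxy)phenoxy]oxane (racemic) | Brc1cc(O[Si](C)(C)C(C)(C)C)c(O[Si](C)(C)C(C)(C)C)cc1OC1CCCCO1 | intermediate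
23 | [4,5-bis(tert-butyldimethylsilyloxy)-2-(oxan-2-yloxy)phenyl]lithium | [Li]c1cc(O[Si](C)(C)C(C)(C)C)c(O[Si](C)(C)C(C)(C)C)cc1OC1CCCCO1 | intermediate
24 | [4,5-bis(tert-butyldimethylsilyloxy)-2-(oxan-2-yloxy)phenyl][(1S,2S,4aS,8aS)-2,5,5,8a-tetramethyldecahydronaphthalen-1-yl]methanol (epimers at carbinol and acetal carbons) | C[C@H]1CC[C@H]2C(C)(C)CCC[C@]2(C)[C@H]1C(O)c1cc(O[Si](C)(C)C(C)(C)C)c(O[Si](C)(C)C(C)(C)C)cc1OC1CCCCO1 | intermediate
25 | 4,5-bis(tert-butyldimethylsilyloxy)-2-{hydroxy[(1S,2S,4aS,8aS)-2,5,5,8a-tetramethyldecahydronaphthalen-1-yl]methyl}phenol (carbinol epimers) | C[C@H]1CC[C@H]2C(C)(C)CCC[C@]2(C)[C@H]1C(O)c1cc(O[Si](C)(C)C(C)(C)C)c(O[Si](C)(C)C(C)(C)C)cc1O | intermediate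
26 | 4,5-bis(tert-butyldimethylsilyloxy)-2-{(E)-[(2S,4aS,8aS)-2,5,5,8a-tetramethyloctahydronaphthalen-1(2H)-ylidene]methyl}phenol | C[C@H]1CC[C@H]2C(C)(C)CCC[C@]2(C)/C1=C/c1cc(O[Si](C)(C)C(C)(C)C)c(O[Si](C)(C)C(C)(C)C)cc1O | intermediate
27 | 3,4-bis(tert-butyldimethylsilyloxy)-2-(hydroxymethyl)-6-{(E)-[(2S,4aS,8aS)-2,5,5,8a-tetramethyloctahydronaphthalen-1(2H)-ylidene]methyl}phenol | C[C@H]1CC[C@H]2C(C)(C)CCC[C@]2(C)/C1=C/c1cc(O[Si](C)(C)C(C)(C)C)c(O[Si](C)(C)C(C)(C)C)c(CO)c1O | intermediate
28 | 5,6-bis(tert-butyldimethylsilyloxy)-2-hydroxy-3-{(E)-[(2S,4aS,8aS)-2,5,5,8a-tetramethyloctahydronaphthalen-1(2H)-ylidene]methyl}benzaldehyde | C[C@H]1CC[C@H]2C(C)(C)CCC[C@]2(C)/C1=C/c1cc(O[Si](C)(C)C(C)(C)C)c(O[Si](C)(C)C(C)(C)C)c(C=O)c1O | intermediate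
29 | 3,4-bis(tert-butyldimethylsilyloxy)-2-formyl-6-{(E)-[(2S,4aS,8aS)-2,5,5,8a-tetramethyloctahydronaphthalen-1(2H)-ylidene]methyl}phenyl hydrogen sulfate | C[C@H]1CC[C@H]2C(C)(C)CCC[C@]2(C)/C1=C/c1cc(O[Si](C)(C)C(C)(C)C)c(O[Si](C)(C)C(C)(C)C)c(C=O)c1OS(=O)(=O)O | intermediate
30 | 2-formyl-3,4-dihydroxy-6-{(E)-[(2S,4aS,8aS)-2,5,5,8a-tetramethyloctahydronaphthalen-1(2H)-ylidene]methyl}phenyl hydrogen sulfate | C[C@H]1CC[C@H]2C(C)(C)CCC[C@]2(C)/C1=C/c1cc(O)c(O)c(C=O)c1OS(=O)(=O)O | target

Total step count: 17. Longest linear sequence: 12 steps (steps 1, 3–8 and 13–17); steps 2 and 9–12 prepare the two side fragments.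

Steps most likely to fail

Step 5. The fully substituted diene terminus and the neopentyl β-carbon of the enal may stall iminium turnover, or the developing 1,3-diaxial methyl/methyl contact may erode endo and facial selectivity so that cis-fused or poorly enriched adduct forms. Fallback (sets out from 5, returns at 13): stereocontrol is handed to a covalently bound auxiliary and a Lewis acid. Aldehyde 5 is olefinated with diethyl {2-[(4S)-4-benzyl-2-oxooxazolidin-3-yl]-2-oxoethyl}phosphonate (LiCl, i-Pr2NEt, MeCN) to give (4S)-4-benzyl-3-[(E)-4,4-dimethylhepta-2,6-dienoyl]oxazolidin-2-one F1. 9-BBN converts its terminal alkene into the B-alkyl-9-borabicyclononane F2, which is coupled with 4 as in step 3 to give the triene imide F3. Me2AlCl (2.5 equiv, CH2Cl2, −30 °C; the first equivalent caps the alcohol as its aluminium alkoxide) should promote the intramolecular Diels–Alder reaction of the chelated s-cis imide, endo and anti to the benzyl group, to give the cycloadduct imide F4. Me(MeO)NH·HCl/AlMe3 exchanges the auxiliary for the N-methoxy-N-methylamide F5, and i-Bu2AlH (THF, −78 °C) reduces it to 13.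

Step 7. The tetrasubstituted alkene between C8 and quaternary C10 may fail to bind iridium, or hydrogen may be delivered without face control. Fallback (sets out from 14, returns at 15): the C8 hydrogen is delivered intramolecularly with transposition of the alkene, and C9 is set by hydroboration. MnO2 (CH2Cl2) oxidises 14 to the enal (4aS,8aS)-2,5,5,8a-tetramethyl-3,4,4a,5,6,7,8,8a-octahydronaphthalene-1-carbaldehyde F6, and TsNHNH2 (EtOH, 60 °C) gives its tosylhydrazone F7. Catecholborane (CHCl3, 0 °C) then NaOAc·3H2O (reflux) reduces the C=N bond and eliminates sulfinate to the allylic diazene F8. F8 loses dinitrogen in a retro-ene shift that should place hydrogen on the open α face of C8 and give (2S,4aS,8aS)-2,5,5,8a-tetramethyl-1-methylidenedecahydronaphthalene F9. 9-BBN adds from the same α face to give the alkylborane F10, and NaOH/H2O2 oxidises it to 15.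

Step 15. Hydroxymethylation at the crowded C5′ position between a silyl ether and the phenol may be slow, and the basic magnesium medium may begin to cleave the aryl silyl ethers. Fallback (sets out from 26, returns at 28): the one-carbon unit is delivered by a boron template under weakly acidic conditions and oxidised separately. PhB(OH)2, paraformaldehyde and catalytic propionic acid (toluene, reflux, water removal) convert 26 into the 2-phenyl-4H-1,3,2-benzodioxaborin F11. Exchange with propane-1,3-diol releases the hydroxymethyl phenol 27, here isolated, and MnO2 (CH2Cl2) oxidises its benzylic alcohol to 28.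

Further compounds
F1 | step 5 | (4S)-4-benzyl-3-[(E)-4,4-dimethylhepta-2,6-dienoyl]oxazolidin-2-one | C=CCC(C)(C)/C=C/C(=O)N1C(=O)OC[C@@H]1Cc1ccccc1
F2 | step 5 | (4S)-4-benzyl-3-[(E)-7-(9-borabicyclo[3.3.1]nonan-9-yl)-4,4-dimethylhept-2-enoyl]oxazolidin-2-one | O=C(/C=C/C(C)(C)CCCB1C2CCCC1CCC2)N1C(=O)OC[C@@H]1Cc1ccccc1
F3 | step 5 | (4S)-4-benzyl-3-[(2E,8Z)-9-(hydroxymethyl)-4,4,8,10-tetramethylundeca-2,8,10-trienoyl]oxazolidin-2-one | C/C(CCCC(C)(C)/C=C/C(=O)N1C(=O)OC[C@@H]1Cc1ccccc1)=C(/CO)C(C)=C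
F4 | step 5 | (4S)-4-benzyl-3-{[(1S,4aS,8aS)-4-(hydroxymethyl)-3,4a,8,8-tetramethyl-1,2,4a,5,6,7,8,8a-octahydronaphthalen-1-yl]carbonyl}oxazolidin-2-one | CC1=C(CO)[C@@]2(C)CCCC(C)(C)[C@@H]2[C@@H](C(=O)N3C(=O)OC[C@@H]3Cc4ccccc4)C1
F5 | step 5 | (1S,4aS,8aS)-4-(hydroxymethyl)-N-methoxy-N,3,4a,8,8-pentamethyl-1,2,4a,5,6,7,8,8a-octahydronaphthalene-1-carboxamide | CC1=C(CO)[C@@]2(C)CCCC(C)(C)[C@@H]2[C@@H](C(=O)N(C)OC)C1
F6 | step 7 | (4aS,8aS)-2,5,5,8a-tetramethyl-3,4,4a,5,6,7,8,8a-octahydronaphthalene-1-carbaldehyde | CC1=C(C=O)[C@@]2(C)CCCC(C)(C)[C@@H]2CC1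
F7 | step 7 | N'-{(E)-[(4aS,8aS)-2,5,5,8a-tetramethyl-3,4,4a,5,6,7,8,8a-octahydronaphthalen-1-yl]methylidene}-4-methylbenzenesulfonohydrazide | CC1=C(/C=N/NS(=O)(=O)c2ccc(C)cc2)[C@@]2(C)CCCC(C)(C)[C@@H]2CC1
F8 | step 7 | {[(4aS,8aS)-2,5,5,8a-tetramethyl-3,4,4a,5,6,7,8,8a-octahydronaphthalen-1-yl]methyl}diazene | CC1=C(CN=N)[C@@]2(C)CCCC(C)(C)[C@@H]2CC1
F9 | step 7 | (2S,4aS,8aS)-2,5,5,8a-tetramethyl-1-methylidenedecahydronaphthalene | C[C@H]1CC[C@H]2C(C)(C)CCC[C@]2(C)C1=C
F10 | step 7 | 9-{[(1S,2S,4aS,8aR)-2,5,5,8a-tetramethyldecahydronaphthalen-1-yl]methyl}-9-borabicyclo[3.3.1]nonane | C[C@H]1CC[C@H]2C(C)(C)CCC[C@]2(C)[C@H]1CB1C2CCCC1CCC2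
F11 | step 15 | 5,6-bis(tert-butyldimethylsilyloxy)-2-phenyl-8-{(E)-[(2S,4aS,8aS)-2,5,5,8a-tetramethyloctahydronaphthalen-1(2H)-ylidene]methyl}-4H-1,3,2-benzodioxaborinine | C[C@H]1CC[C@H]2C(C)(C)CCC[C@]2(C)/C1=C/c1cc(O[Si](C)(C)C(C)(C)C)c(O[Si](C)(C)C(C)(C)C)c2c1OB(c1ccccc1)OC2
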